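**Remark on the chemistry:** the C8–C3' biaryl axis is drawn without configuration and is treated as configurationally undefined, so the route contains no stereocontrolled step.

## Analysis of the target

The target is a biflavone of six rings: a chrysoeriol unit (rings A, C and B; 5-OH, 7-OH, 4'-OH, 3'-OMe) and an apigenin unit (5-OH, 7-OH, 4'-OH). The two are joined by one bond between C8 of the chrysoeriol ring A and C3' of the apigenin ring B. There is no stereogenic centre; the axis carries three ortho substituents (O7, the C8a–O1 side, O4') but no configuration is specified. Sensitive features are six phenols, two of them chelated to the C4 carbonyls, one aryl methyl ether that must survive the final unmasking, and two chromone rings that open under hot hydroxide. The first difficulty is the biaryl bond: it sits at the most hindered carbon of a phloroglucinol ring, so any substitution or cross-coupling approach must tell C8 from C6 and force a tri-ortho-substituted coupling. The second difficulty is distinguishing one methyl ether from six hydroxyls, which fixes isopropyl as the protecting group throughout. The strategy rests on this feature: O1, C8a, C4a and C4 of the chrysoeriol unit are already the atoms of a 4-pyranone, and ring A adds only C8, C7, C6 and C5, oxygenated at C7 and C5 like an acetoacetate chain. If C8, carrying its aryl group, is attached to the pyranone carbon next to the ring oxygen, closing C5 onto the neighbouring pyranone CH can only give the 8-aryl isomer.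

## Retrosynthetic reasoning

**25 to 24.** The last operation cuts six O–isopropyl bonds of 24. A boron trihalide removes secondary alkyl aryl ethers much faster than a methyl ether, so the single 3'-OMe can be carried unprotected from the first step.

**24 to 19 and 21.** Ring C of the apigenin unit is opened at O1–C2 and C2–C3, giving chalcone 22 and, behind it, aldehyde 19 and acetophenone 21. This half has no regiochemical problem, its phloroglucinol ring comes ready-made from 20, and attaching it last keeps the heavy half out of the thermolysis.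

**19 to 17.** The formyl carbon of 19 is traced to the aryl bromide of 18, and 18 to the diphenol 17 by two O-isopropylations. A bromide is chosen as the latent aldehyde because it is inert to amide bases, enolates, acid and heat, all of which the earlier steps use.

**17 to 14 (key disconnection).** Ring A is cut at C4a–C5 and unravelled, so that C8, C7, C6 and C5 become the four-carbon β-ketoester chain of 14 hanging from C2 of a 4-pyranone. This removes the biaryl coupling altogether, because the aryl group is already on the carbon that becomes C8. The forward reaction must turn the ester into a ketene and bond it to the pyranone CH.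

**14 to 11 and 12.** The bond between the ketone carbon and the CH2 of the ketoester is cut, leading to the carboxylic acid 11 and the malonate half-ester 12. A decarboxylative acylation under nearly neutral conditions is needed because the CH of 11 is very acidic.

**11 to 9.** The carboxyl carbon is removed from the doubly activated benzylic position, leaving the 2-benzyl-4-pyranone 9. The forward step is a lateral metalation and carboxylation at the only strongly acidic site.

**9 to 3 and 6.** The pyranone is opened at one C–O bond to the 1,3,5-triketone 8, which is cut between C3 and C2 of the future pyranone into the β-diketone 3 and the arylacetate 6. The dianion of 3 has a single terminal carbanion, so the acylation has one possible site.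

**Building blocks.** 3 comes from 1 by O-isopropylation (2) and Claisen condensation with an acetate ester. 6 comes from 4 by O-isopropylation (5) and para bromination. 21 comes from 20 by double O-isopropylation.

## Alternatives that were turned down

**Alternative 1: two-directional double Baker–Venkataraman.** Both rings C are opened at C2–C3. The forward key step treats the bis-ester A2 with excess base so that each acetyl enolate attacks its neighbouring ester carbonyl, giving the bis(1,3-diketone) A1 without closing a ring; acid then closes both pyranones.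
- For: every operation has close precedent, both flavone rings arise in two operations, and the end game after the key step is short.
- Against: A2 already contains the complete tri-ortho-substituted biaryl, so the hindered coupling and the C8/C6 question are only moved to an earlier cross-coupling. The phenol to be acylated on the core lies between an acetyl group and the new aryl ring, so esterification is slow. Two different acyl transfers must run in one pot while ester cleavage competes.
- Comparison: on reliability and on the length of the end game this alternative is stronger. The chosen strategy offers instead a ring A that is built with the aryl group in place, with no hindered cross-coupling and no halogenation regiochemistry.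

**Alternative 2: nitrile oxide cycloaddition masking the apigenin diketone.** The apigenin C3–C4 bond is cut in masked form. The persistent di-ortho-substituted nitrile oxide A4 adds to the terminal alkyne A5 and gives the 3,5-diarylisoxazole A3, a latent 1,3-diketone.
- For: the cycloaddition is neutral, fully regioselective with a terminal alkyne, and gentler on the existing chromone than a hydroxide-mediated aldol.
- Against: A5 is the complete 8-aryl chrysoeriol, so the hard half must exist before the key step and the biaryl problem is untouched. Unmasking needs reductive N–O cleavage next to a reducible chromone, then hydrolysis, acetal removal and cyclodehydration, so several operations replace the two of the chalcone route. An extra orthogonal protecting group is carried.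
- Comparison: it is at least as strong as the chosen end game on chemoselectivity in building the apigenin ring, but weaker on step economy, and it says nothing on how ring A with its C8 aryl is obtained, which is what the chosen strategy addresses.

**Alternative 3: acylative closure of the chrysoeriol ring C.** The C4–C4a bond is cut. The activated carboxyl of the (Z)-3-aryloxy-3-arylacrylic acid A7 acylates the aryloxy ring and gives the hexa-O-isopropyl biflavone A6, which is identical with 24.
- For: only one ortho position of the aryloxy ring is free, so the 8-aryl pattern is unambiguous, and the ring closure is a known chromone synthesis that delivers the penultimate compound directly.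
- Against: the strong protic or Lewis acids needed for the acylation are the ones that cleave isopropyl ethers on a phloroglucinol ring. Only the Z acid can close. The phenol precursor of A7 is a mono-unprotected 2-aryl phloroglucinol carrying a whole flavone, so the hindered biaryl bond must again be made by cross-coupling.
- Comparison: this alternative is stronger in precedent for the ring-closing event and in convergence. The chosen strategy avoids the biaryl coupling and places its one uncertain step early, on a small molecule, where failure costs little.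

Key step: step 9

## Route

Step 1
Reactants: 1 acetovanillone
Product: 2 1-(4-isopropoxy-3-methoxyphenyl)ethan-1-one
Conditions: 2-bromopropane, K2CO3, DMF, 70 °C
Reagents that add atoms: 2-bromopropane, CC(C)Br
Why: Williamson etherification of the only phenol; the isopropyl ether is stable to all later bases, acids and heat and is removable beside the methyl ether at the end.

Step 2
Reactants: 2 1-(4-isopropoxy-3-methoxyphenyl)ethan-1-one
Product: 3 1-(4-isopropoxy-3-methoxyphenyl)butane-1,3-dione
Conditions: NaH, EtOAc, THF, reflux; aq. HCl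
Reagents that add atoms: ethyl acetate, CCOC(C)=O
Why: Crossed Claisen condensation of an aryl methyl ketone enolate with an acetate ester; formation of the stable diketone enolate drives the equilibrium.

Step 3
Reactants: 4 methyl 2-(2-hydroxyphenyl)acetate
Product: 5 methyl 2-(2-isopropoxyphenyl)acetate
Conditions: 2-bromopropane, K2CO3, DMF, 60 °C
Reagents that add atoms: 2-bromopropane, CC(C)Br
Why: Williamson etherification; carbonate is too weak to enolize the arylacetate, so O-alkylation of the phenoxide is the only pathway.

Step 4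
Reactants: 5 methyl 2-(2-isopropoxyphenyl)acetate
Product: 6 methyl 2-(5-bromo-2-isopropoxyphenyl)acetate
Conditions: NBS, MeCN, 0 °C to rt, dark
Reagents that add atoms: N-bromosuccinimide, O=C1CCC(=O)N1Br
Why: Electrophilic aromatic bromination; the alkoxy group directs para, and the ortho position is shielded by the isopropyl group, so the bromine should enter at C5.

Step 5
Reactants: 3 1-(4-isopropoxy-3-methoxyphenyl)butane-1,3-dione; 6 methyl 2-(5-bromo-2-isopropoxyphenyl)acetate
Product: 8 1-(5-bromo-2-isopropoxyphenyl)-6-(4-isopropoxy-3-methoxyphenyl)hexane-2,4,6-trione, via dilithio dianion 7 (not isolated)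
Conditions: 3 (2.1 equiv), LiN(iPr)2 (4.2 equiv), THF, −78 to 0 °C; then 6 (1 equiv), −78 °C to rt; aq. HCl
Reagents that add atoms: none
Why: Harris-type acylation of a β-diketone dianion at its terminal carbanion, the only site of 7 that is not stabilized twice; the second equivalent of dianion takes up the acidic triketone, and the aryl bromide is inert to amide bases at these temperatures.

Step 6
Reactants: 8 1-(5-bromo-2-isopropoxyphenyl)-6-(4-isopropoxy-3-methoxyphenyl)hexane-2,4,6-trione
Product: 9 2-[(5-bromo-2-isopropoxyphenyl)methyl]-6-(4-isopropoxy-3-methoxyphenyl)-4H-pyran-4-one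
Conditions: TsOH·H2O (cat.), toluene, reflux, Dean–Stark
Reagents that add atoms: none
Why: Acid-catalysed cyclodehydration of a 1,3,5-triketone; attack of one terminal enol oxygen on the other terminal carbonyl gives a single 4-pyranone whichever end attacks, and acid favours this over the base-mediated aldol to a resorcinol.

Step 7
Reactants: 9 2-[(5-bromo-2-isopropoxyphenyl)methyl]-6-(4-isopropoxy-3-methoxyphenyl)-4H-pyran-4-one
Product: 11 2-(5-bromo-2-isopropoxyphenyl)-2-[6-(4-isopropoxy-3-methoxyphenyl)-4-oxo-4H-pyran-2-yl]acetic acid (racemic), via lithiated pyranone 10 (not isolated)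
Conditions: LiN(SiMe3)2, THF, −78 °C; CO2; cold aq. HCl to pH 3, 0 °C
Reagents that add atoms: carbon dioxide, O=C=O
Why: Lateral metalation and carboxylation of a 2-alkyl-4-pyranone; the CH2 is benzylic and vinylogously alpha to the pyranone carbonyl, so it is by far the most acidic site, and the extended enolate reacts at the exocyclic carbon. The acid is isolated cold and used at once because it is a vinylogous β-keto acid.

Step 8
Reactants: 11 2-(5-bromo-2-isopropoxyphenyl)-2-[6-(4-isopropoxy-3-methoxyphenyl)-4-oxo-4H-pyran-2-yl]acetic acid; 12 mono-tert-butyl malonate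
Product: 14 tert-butyl 4-(5-bromo-2-isopropoxyphenyl)-4-[6-(4-isopropoxy-3-methoxyphenyl)-4-oxo-4H-pyran-2-yl]-3-oxobutanoate (racemic, enolizable), via acyl imidazole 13 (not isolated)
Conditions: CDI, THF, 0 °C to rt; then 12, MgCl2, Et3N, THF/MeCN, rt to 40 °C; aq. citric acid
Reagents that add atoms: none
Why: Masamune homologation: the magnesium enolate of the malonate half-ester C-acylates the acyl imidazole under nearly neutral conditions and loses CO2, which avoids strong base on the acidic CH of 11.

Step 9
Reactants: 14 tert-butyl 4-(5-bromo-2-isopropoxyphenyl)-4-[6-(4-isopropoxy-3-methoxyphenyl)-4-oxo-4H-pyran-2-yl]-3-oxobutanoate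
Product: 17 8-(5-bromo-2-isopropoxyphenyl)-5,7-dihydroxy-2-(4-isopropoxy-3-methoxyphenyl)-4H-chromen-4-one, via acylketene 15 (not isolated), via cyclohexadienone 16 (not isolated)
Conditions: xylene (0.005 M), 140 °C, N2 sweep to remove tBuOH
Reagents that add atoms: none
Why: Proposed new method: on heating, the tert-butyl β-ketoester should lose tert-butanol in a unimolecular elimination to give acylketene 15, the known behaviour of tert-butyl acetoacetates and dioxinones. The ketone of 15 enolizes toward the CH that carries both the pyranone and the aryl ring, which lines up the ketene C=C, the enol C=C and the pyranone C2=C3 bond as a hexatriene, and thermally allowed disrotatory 6π-electrocyclization then joins the ketene carbon to pyranone C3 to give cyclohexadienone 16. The closest known reaction type is the dienylketene electrocyclization that ends the Danheiser benzannulation, fed here by an acylketene instead of a cyclobutenone opening. The one ring formed is the six-membered carbocycle, ring A, closed by 6π-electrocyclization; polar attack of the nucleophilic vinylogous-ester carbon C3 on the ketene carbon would form the same C4a–C5 bond, so both pathways converge. The C4a stereocentre of 16 is transient and is erased when the doubly activated C4a–H tautomerizes to the phenol, so no new stereocentre remains, and aromatization with a chelated 5-OH drives the sequence. The step needs closure onto the pyranone CH and not onto the free ortho CH of the bromoaryl ring: the pyranone C2=C3 bond is a localized, electron-rich enol-ether double bond, whereas attack on the benzene ring would break aromaticity at a carbon meta to the isopropoxy group. It also needs the enol isomer with ketenyl group and pyranone cis, reached by keto–enol equilibration at this temperature, and it needs the ketene to escape dimerization and recapture, which high dilution and removal of tert-butanol provide. The aryl group ends at C8 by connectivity alone.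

Step 10
Reactants: 17 8-(5-bromo-2-isopropoxyphenyl)-5,7-dihydroxy-2-(4-isopropoxy-3-methoxyphenyl)-4H-chromen-4-one
Product: 18 8-(5-bromo-2-isopropoxyphenyl)-5,7-diisopropoxy-2-(4-isopropoxy-3-methoxyphenyl)-4H-chromen-4-one
Conditions: 2-bromopropane (excess), K2CO3, DMF, 80 °C, sealed
Reagents that add atoms: 2-bromopropane, CC(C)Br
Why: Williamson etherification; the 7-OH reacts first, and the chelated 5-OH follows with excess halide and heat, so that no free phenol interferes with the palladium and aldol steps.

Step 11
Reactants: 18 8-(5-bromo-2-isopropoxyphenyl)-5,7-diisopropoxy-2-(4-isopropoxy-3-methoxyphenyl)-4H-chromen-4-one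
Product: 19 3-[5,7-diisopropoxy-2-(4-isopropoxy-3-methoxyphenyl)-4-oxo-4H-chromen-8-yl]-4-isopropoxybenzaldehyde
Conditions: Pd(OAc)2 (cat.), nBuP(1-adamantyl)2, TMEDA, CO/H2 (1:1, 5 bar), toluene, 100 °C
Reagents that add atoms: carbon monoxide, [C-]#[O+]
Why: Palladium-catalysed reductive carbonylation (formylation) of an aryl bromide: oxidative addition, CO insertion and hydrogenolysis of the acyl palladium species; the bromide is para to an alkoxy group and unhindered, and the chromone is inert, whereas a lithium–halogen exchange would attack it.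

Step 12
Reactants: 20 2',4',6'-trihydroxyacetophenone
Product: 21 1-(2-hydroxy-4,6-diisopropoxyphenyl)ethan-1-one
Conditions: 2-bromopropane (2.1 equiv), K2CO3, DMF, 60 °C
Reagents that add atoms: 2-bromopropane, CC(C)Br
Why: Williamson etherification that stops after two alkylations, because the last hydroxyl is hydrogen-bonded to the acetyl group and much less nucleophilic.

Step 13
Reactants: 19 3-[5,7-diisopropoxy-2-(4-isopropoxy-3-methoxyphenyl)-4-oxo-4H-chromen-8-yl]-4-isopropoxybenzaldehyde; 21 1-(2-hydroxy-4,6-diisopropoxyphenyl)ethan-1-one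
Product: 22 (E)-3-{3-[5,7-diisopropoxy-2-(4-isopropoxy-3-methoxyphenyl)-4-oxo-4H-chromen-8-yl]-4-isopropoxyphenyl}-1-(2-hydroxy-4,6-diisopropoxyphenyl)prop-2-en-1-one
Conditions: KOH (50% aq.), EtOH/THF, rt; aq. HCl
Reagents that add atoms: none
Why: Claisen–Schmidt condensation; the aldehyde cannot enolize, dehydration gives the conjugated E enone, and a flavone without free hydroxyls tolerates hydroxide at room temperature.

Step 14
Reactants: 22 (E)-3-{3-[5,7-diisopropoxy-2-(4-isopropoxy-3-methoxyphenyl)-4-oxo-4H-chromen-8-yl]-4-isopropoxyphenyl}-1-(2-hydroxy-4,6-diisopropoxyphenyl)prop-2-en-1-one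
Product: 24 8-[5-(5,7-diisopropoxy-4-oxo-4H-chromen-2-yl)-2-isopropoxyphenyl]-5,7-diisopropoxy-2-(4-isopropoxy-3-methoxyphenyl)-4H-chromen-4-one, via flavanone 23 (not isolated)
Conditions: I2 (10 mol%), DMSO, 130 °C
Reagents that add atoms: none
Why: Iodine-mediated oxidative cyclization of a 2'-hydroxychalcone: oxa-Michael closure to flavanone 23, alpha-iodination and loss of HI, with DMSO reoxidizing iodide; partial loss of a peri isopropyl group would be harmless before the next step.

Step 15
Reactants: 24 8-[5-(5,7-diisopropoxy-4-oxo-4H-chromen-2-yl)-2-isopropoxyphenyl]-5,7-diisopropoxy-2-(4-isopropoxy-3-methoxyphenyl)-4H-chromen-4-one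
Product: 25 8-[5-(5,7-dihydroxy-4-oxo-4H-chromen-2-yl)-2-hydroxyphenyl]-5,7-dihydroxy-2-(4-hydroxy-3-methoxyphenyl)-4H-chromen-4-one (CNP0179340.0)
Conditions: BCl3 (excess), CH2Cl2, −78 °C to rt; then MeOH/H2O
Reagents that add atoms: none
Why: Lewis-acid dealkylation; BCl3 complexes the ether oxygens and chloride removes the secondary isopropyl groups, the chelated C5 ethers first, while the primary methyl ether reacts far more slowly at or below room temperature.

## Compound list

1 | acetovanillone | CC(=O)c1ccc(O)c(OC)c1 | starting material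
2 | 1-(4-isopropoxy-3-methoxyphenyl)ethan-1-one | CC(=O)c1ccc(OC(C)C)c(OC)c1 | intermediate
3 | 1-(4-isopropoxy-3-methoxyphenyl)butane-1,3-dione | CC(=O)CC(=O)c1ccc(OC(C)C)c(OC)c1 | intermediate
4 | methyl 2-(2-hydroxyphenyl)acetate | COC(=O)Cc1ccccc1O | starting material
5 | methyl 2-(2-isopropoxyphenyl)acetate | COC(=O)Cc1ccccc1OC(C)C | intermediate
6 | methyl 2-(5-bromo-2-isopropoxyphenyl)acetate | COC(=O)Cc1cc(Br)ccc1OC(C)C | intermediate
7 | dilithio dianion of 3, deprotonated at C2 and at the terminal methyl (not isolated) | [Li+].[Li+].[CH2-]C(=O)[CH-]C(=O)c1ccc(OC(C)C)c(OC)c1 | intermediate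
8 | 1-(5-bromo-2-isopropoxyphenyl)-6-(4-isopropoxy-3-methoxyphenyl)hexane-2,4,6-trione | COc1cc(C(=O)CC(=O)CC(=O)Cc2cc(Br)ccc2OC(C)C)ccc1OC(C)C | intermediate
9 | 2-[(5-bromo-2-isopropoxyphenyl)methyl]-6-(4-isopropoxy-3-methoxyphenyl)-4H-pyran-4-one | COc1cc(-c2cc(=O)cc(Cc3cc(Br)ccc3OC(C)C)o2)ccc1OC(C)C | intermediate
10 | lithium salt of 9, deprotonated at the benzylic carbon (not isolated) | [Li+].COc1cc(-c2cc(=O)cc([CH-]c3cc(Br)ccc3OC(C)C)o2)ccc1OC(C)C | intermediate
11 | 2-(5-bromo-2-isopropoxyphenyl)-2-[6-(4-isopropoxy-3-methoxyphenyl)-4-oxo-4H-pyran-2-yl]acetic acid (racemic) | COc1cc(-c2cc(=O)cc(C(C(=O)O)c3cc(Br)ccc3OC(C)C)o2)ccc1OC(C)C | intermediate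
12 | mono-tert-butyl malonate | CC(C)(C)OC(=O)CC(=O)O | starting material
13 | 2-(5-bromo-2-isopropoxyphenyl)-1-(imidazol-1-yl)-2-[6-(4-isopropoxy-3-methoxyphenyl)-4-oxo-4H-pyran-2-yl]ethan-1-one (racemic, not isolated) | COc1cc(-c2cc(=O)cc(C(C(=O)n3ccnc3)c3cc(Br)ccc3OC(C)C)o2)ccc1OC(C)C | intermediate
14 | tert-butyl 4-(5-bromo-2-isopropoxyphenyl)-4-[6-(4-isopropoxy-3-methoxyphenyl)-4-oxo-4H-pyran-2-yl]-3-oxobutanoate (racemic, enolizable) | CC(C)(C)OC(=O)CC(=O)C(c1cc(=O)cc(-c2ccc(OC(C)C)c(OC)c2)o1)c1cc(Br)ccc1OC(C)C | intermediate
15 | 4-(5-bromo-2-isopropoxyphenyl)-4-[6-(4-isopropoxy-3-methoxyphenyl)-4-oxo-4H-pyran-2-yl]but-1-ene-1,3-dione, the acylketene, drawn as its keto tautomer (not isolated) | O=C=CC(=O)C(c1cc(=O)cc(-c2ccc(OC(C)C)c(OC)c2)o1)c1cc(Br)ccc1OC(C)C | intermediate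
16 | 8-(5-bromo-2-isopropoxyphenyl)-7-hydroxy-2-(4-isopropoxy-3-methoxyphenyl)-4aH-chromene-4,5-dione (racemic, not isolated) | O=C1C=C(O)C(c3cc(Br)ccc3OC(C)C)=C2OC(c3ccc(OC(C)C)c(OC)c3)=CC(=O)C12 | intermediate
17 | 8-(5-bromo-2-isopropoxyphenyl)-5,7-dihydroxy-2-(4-isopropoxy-3-methoxyphenyl)-4H-chromen-4-one | COc1cc(-c2cc(=O)c3c(O)cc(O)c(-c4cc(Br)ccc4OC(C)C)c3o2)ccc1OC(C)C | intermediate
18 | 8-(5-bromo-2-isopropoxyphenyl)-5,7-diisopropoxy-2-(4-isopropoxy-3-methoxyphenyl)-4H-chromen-4-one | COc1cc(-c2cc(=O)c3c(OC(C)C)cc(OC(C)C)c(-c4cc(Br)ccc4OC(C)C)c3o2)ccc1OC(C)C | intermediate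
19 | 3-[5,7-diisopropoxy-2-(4-isopropoxy-3-methoxyphenyl)-4-oxo-4H-chromen-8-yl]-4-isopropoxybenzaldehyde | COc1cc(-c2cc(=O)c3c(OC(C)C)cc(OC(C)C)c(-c4cc(C=O)ccc4OC(C)C)c3o2)ccc1OC(C)C | intermediate
20 | 2',4',6'-trihydroxyacetophenone | CC(=O)c1c(O)cc(O)cc1O | starting material
21 | 1-(2-hydroxy-4,6-diisopropoxyphenyl)ethan-1-one | CC(=O)c1c(O)cc(OC(C)C)cc1OC(C)C | intermediate
22 | (E)-3-{3-[5,7-diisopropoxy-2-(4-isopropoxy-3-methoxyphenyl)-4-oxo-4H-chromen-8-yl]-4-isopropoxyphenyl}-1-(2-hydroxy-4,6-diisopropoxyphenyl)prop-2-en-1-one | COc1cc(-c2cc(=O)c3c(OC(C)C)cc(OC(C)C)c(-c4cc(/C=C/C(=O)c5c(O)cc(OC(C)C)cc5OC(C)C)ccc4OC(C)C)c3o2)ccc1OC(C)C | intermediate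
23 | 2-{3-[5,7-diisopropoxy-2-(4-isopropoxy-3-methoxyphenyl)-4-oxo-4H-chromen-8-yl]-4-isopropoxyphenyl}-5,7-diisopropoxychroman-4-one (racemic, not isolated) | COc1cc(-c2cc(=O)c3c(OC(C)C)cc(OC(C)C)c(-c4cc(C5CC(=O)c6c(OC(C)C)cc(OC(C)C)cc6O5)ccc4OC(C)C)c3o2)ccc1OC(C)C | intermediate
24 | 8-[5-(5,7-diisopropoxy-4-oxo-4H-chromen-2-yl)-2-isopropoxyphenyl]-5,7-diisopropoxy-2-(4-isopropoxy-3-methoxyphenyl)-4H-chromen-4-one | COc1cc(-c2cc(=O)c3c(OC(C)C)cc(OC(C)C)c(-c4cc(-c5cc(=O)c6c(OC(C)C)cc(OC(C)C)cc6o5)ccc4OC(C)C)c3o2)ccc1OC(C)C | intermediate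
25 | 8-[5-(5,7-dihydroxy-4-oxo-4H-chromen-2-yl)-2-hydroxyphenyl]-5,7-dihydroxy-2-(4-hydroxy-3-methoxyphenyl)-4H-chromen-4-one | COc1cc(-c2cc(=O)c3c(O)cc(O)c(-c4cc(-c5cc(=O)c6c(O)cc(O)cc6o5)ccc4O)c3o2)ccc1O | target

## Step count and least certain steps

Total step count: 15. Longest linear sequence: 12 steps (1, 2, 5, 6, 7, 8, 9, 10, 11, 13, 14, 15; the branch through steps 3 and 4 is equally long).

**Step 9 (key step).** Three things may go wrong. The ketene may close onto the bromoaryl ring or dimerize instead of closing onto the pyranone. The ester may lose isobutene and CO2 and give a methyl ketone before any ketene forms. The enol may stay in the geometry that cannot cyclize. All three follow from the fact that the closure competes with faster unimolecular or bimolecular exits of a very reactive intermediate. The fallback uses known chemistry, sets out from 21 and returns at 19, bypassing steps 1 to 11: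
- 21 is iodinated ortho to its free hydroxyl (N-iodosuccinimide, cat. TFA, MeCN) to give 1-(2-hydroxy-3-iodo-4,6-diisopropoxyphenyl)ethan-1-one F1.
- Claisen–Schmidt condensation with 4-isopropoxy-3-methoxybenzaldehyde F2 (from vanillin and 2-bromopropane) gives (E)-1-(2-hydroxy-3-iodo-4,6-diisopropoxyphenyl)-3-(4-isopropoxy-3-methoxyphenyl)prop-2-en-1-one F3.
- I2 in DMSO closes it to 8-iodo-5,7-diisopropoxy-2-(4-isopropoxy-3-methoxyphenyl)-4H-chromen-4-one F4.
- 3-Bromo-4-isopropoxybenzaldehyde F5 (from 3-bromo-4-hydroxybenzaldehyde) is borylated (bis(pinacolato)diboron, Pd(dppf)Cl2, KOAc) to 4-isopropoxy-3-(4,4,5,5-tetramethyl-1,3,2-dioxaborolan-2-yl)benzaldehyde F6.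
- Suzuki–Miyaura coupling of F4 with F6 (Pd(PPh3)4, K2CO3, DMF/H2O, 90 °C) gives 19.

**Step 5.** Proton transfer from the acidic arylacetate CH2 to the dianion may outrun acyl transfer, returning both partners unchanged or giving self-condensation of the ester. The fallback sets out from 6 and returns at 8. It replaces the Claisen-type acylation by a ketone synthesis that stops at a chelated tetrahedral adduct. 6 is converted with N,O-dimethylhydroxylamine hydrochloride and iPrMgCl into 2-(5-bromo-2-isopropoxyphenyl)-N-methoxy-N-methylacetamide F7, whose alpha protons are less acidic. F7 is added to dianion 7, and since the adduct releases no acidic triketone before work-up, one equivalent of dianion suffices; acid work-up gives 8.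

**Step 7.** Loss of CO2 from the vinylogous β-keto acid during acidification or on standing may return 9, and the ambident anion may be carboxylated at oxygen or at C3. The fallback sets out from 9 and returns at 11. Anion 10, formed with two equivalents of base, is trapped with di-tert-butyl dicarbonate to give tert-butyl 2-(5-bromo-2-isopropoxyphenyl)-2-[6-(4-isopropoxy-3-methoxyphenyl)-4-oxo-4H-pyran-2-yl]acetate F8. F8 can be purified and stored; it is cleaved with TFA in CH2Cl2, where the protonated pyranone cannot decarboxylate through a zwitterion, and evaporation gives 11 for immediate use.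

**Step 8.** Enolization of the acyl imidazole toward a ketene, or slow acyl transfer at the crowded carbonyl, may lead to oligomers or recovered acid. The fallback sets out from 11 and returns at 14. 11 is condensed with Meldrum's acid (EDC·HCl, DMAP, CH2Cl2, 0 °C) to 5-{2-(5-bromo-2-isopropoxyphenyl)-1-hydroxy-2-[6-(4-isopropoxy-3-methoxyphenyl)-4-oxo-4H-pyran-2-yl]ethylidene}-2,2-dimethyl-1,3-dioxane-4,6-dione F9. Heating F9 with tert-butanol in toluene at 80 to 90 °C gives 14 by alcoholysis of the acylketene. If the ketene closes ring A faster than it is trapped, 17 would form directly.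

**Step 13.** The doubly ortho-substituted acetophenone enolate adds slowly, and during the long exposure hydroxide may open the chromone ring of 19 or of the product. The fallback sets out from 19 and returns at 24, replacing the aldol by an acyl transfer:
- 19 is oxidized (NaClO2, NaH2PO4, 2-methyl-2-butene) to 3-[5,7-diisopropoxy-2-(4-isopropoxy-3-methoxyphenyl)-4-oxo-4H-chromen-8-yl]-4-isopropoxybenzoic acid F10.
- Oxalyl chloride and cat. DMF give the acid chloride 3-[5,7-diisopropoxy-2-(4-isopropoxy-3-methoxyphenyl)-4-oxo-4H-chromen-8-yl]-4-isopropoxybenzoyl chloride F11.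
- The dianion of 21 (LiN(SiMe3)2, THF, −78 °C) is C-acylated by F11 to 1-{3-[5,7-diisopropoxy-2-(4-isopropoxy-3-methoxyphenyl)-4-oxo-4H-chromen-8-yl]-4-isopropoxyphenyl}-3-(2-hydroxy-4,6-diisopropoxyphenyl)propane-1,3-dione F12.
- Cyclodehydration of F12 (cat. H2SO4, AcOH, 80 °C) gives 24.

## Further compounds

F1 | step 9 | 1-(2-hydroxy-3-iodo-4,6-diisopropoxyphenyl)ethan-1-one | CC(=O)c1c(O)c(I)c(OC(C)C)cc1OC(C)C
F2 | step 9 | 4-isopropoxy-3-methoxybenzaldehyde | COc1cc(C=O)ccc1OC(C)C
F3 | step 9 | (E)-1-(2-hydroxy-3-iodo-4,6-diisopropoxyphenyl)-3-(4-isopropoxy-3-methoxyphenyl)prop-2-en-1-one | COc1cc(/C=C/C(=O)c2c(O)c(I)c(OC(C)C)cc2OC(C)C)ccc1OC(C)C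
F4 | step 9 | 8-iodo-5,7-diisopropoxy-2-(4-isopropoxy-3-methoxyphenyl)-4H-chromen-4-one | COc1cc(-c2cc(=O)c3c(OC(C)C)cc(OC(C)C)c(I)c3o2)ccc1OC(C)C
F5 | step 9 | 3-bromo-4-isopropoxybenzaldehyde | CC(C)Oc1ccc(C=O)cc1Br
F6 | step 9 | 4-isopropoxy-3-(4,4,5,5-tetramethyl-1,3,2-dioxaborolan-2-yl)benzaldehyde | CC(C)Oc1ccc(C=O)cc1B1OC(C)(C)C(C)(C)O1
F7 | step 5 | 2-(5-bromo-2-isopropoxyphenyl)-N-methoxy-N-methylacetamide | CON(C)C(=O)Cc1cc(Br)ccc1OC(C)C
F8 | step 7 | tert-butyl 2-(5-bromo-2-isopropoxyphenyl)-2-[6-(4-isopropoxy-3-methoxyphenyl)-4-oxo-4H-pyran-2-yl]acetate (racemic) | COc1cc(-c2cc(=O)cc(C(C(=O)OC(C)(C)C)c3cc(Br)ccc3OC(C)C)o2)ccc1OC(C)C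
F9 | step 8 | 5-{2-(5-bromo-2-isopropoxyphenyl)-1-hydroxy-2-[6-(4-isopropoxy-3-methoxyphenyl)-4-oxo-4H-pyran-2-yl]ethylidene}-2,2-dimethyl-1,3-dioxane-4,6-dione (racemic) | COc1cc(-c2cc(=O)cc(C(C(O)=C3C(=O)OC(C)(C)OC3=O)c3cc(Br)ccc3OC(C)C)o2)ccc1OC(C)C
F10 | step 13 | 3-[5,7-diisopropoxy-2-(4-isopropoxy-3-methoxyphenyl)-4-oxo-4H-chromen-8-yl]-4-isopropoxybenzoic acid | COc1cc(-c2cc(=O)c3c(OC(C)C)cc(OC(C)C)c(-c4cc(C(=O)O)ccc4OC(C)C)c3o2)ccc1OC(C)C
F11 | step 13 | 3-[5,7-diisopropoxy-2-(4-isopropoxy-3-methoxyphenyl)-4-oxo-4H-chromen-8-yl]-4-isopropoxybenzoyl chloride | COc1cc(-c2cc(=O)c3c(OC(C)C)cc(OC(C)C)c(-c4cc(C(=O)Cl)ccc4OC(C)C)c3o2)ccc1OC(C)C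
F12 | step 13 | 1-{3-[5,7-diisopropoxy-2-(4-isopropoxy-3-methoxyphenyl)-4-oxo-4H-chromen-8-yl]-4-isopropoxyphenyl}-3-(2-hydroxy-4,6-diisopropoxyphenyl)propane-1,3-dione | COc1cc(-c2cc(=O)c3c(OC(C)C)cc(OC(C)C)c(-c4cc(C(=O)CC(=O)c5c(O)cc(OC(C)C)cc5OC(C)C)ccc4OC(C)C)c3o2)ccc1OC(C)C
A1 | alternative 1 | 1-(2-hydroxy-4,6-diisopropoxyphenyl)-3-{3-[2-hydroxy-4,6-diisopropoxy-3-[3-(4-isopropoxy-3-methoxyphenyl)-3-oxopropanoyl]phenyl]-4-isopropoxyphenyl}propane-1,3-dione | COc1cc(C(=O)CC(=O)c2c(OC(C)C)cc(OC(C)C)c(-c3cc(C(=O)CC(=O)c4c(O)cc(OC(C)C)cc4OC(C)C)ccc3OC(C)C)c2O)ccc1OC(C)C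
A2 | alternative 1 | 2-acetyl-3,5-diisopropoxyphenyl 3-[3-acetyl-2-(4-isopropoxy-3-methoxybenzoyloxy)-4,6-diisopropoxyphenyl]-4-isopropoxybenzoate | COc1cc(C(=O)Oc2c(C(C)=O)c(OC(C)C)cc(OC(C)C)c2-c2cc(C(=O)Oc3cc(OC(C)C)cc(OC(C)C)c3C(C)=O)ccc2OC(C)C)ccc1OC(C)C
A3 | alternative 2 | 3-[2,4-diisopropoxy-6-(methoxymethoxy)phenyl]-5-{3-[5,7-diisopropoxy-2-(4-isopropoxy-3-methoxyphenyl)-4-oxo-4H-chromen-8-yl]-4-isopropoxyphenyl}isoxazole | COCOc1cc(OC(C)C)cc(OC(C)C)c1-c1cc(-c2ccc(OC(C)C)c(-c3c(OC(C)C)cc(OC(C)C)c4c(=O)cc(-c5ccc(OC(C)C)c(OC)c5)oc34)c2)on1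
A4 | alternative 2 | 2,4-diisopropoxy-6-(methoxymethoxy)benzonitrile oxide | COCOc1cc(OC(C)C)cc(OC(C)C)c1C#[N+][O-]
A5 | alternative 2 | 8-(5-ethynyl-2-isopropoxyphenyl)-5,7-diisopropoxy-2-(4-isopropoxy-3-methoxyphenyl)-4H-chromen-4-one | C#Cc1ccc(OC(C)C)c(-c2c(OC(C)C)cc(OC(C)C)c3c(=O)cc(-c4ccc(OC(C)C)c(OC)c4)oc23)c1
A6 | alternative 3 | 8-[5-(5,7-diisopropoxy-4-oxo-4H-chromen-2-yl)-2-isopropoxyphenyl]-5,7-diisopropoxy-2-(4-isopropoxy-3-methoxyphenyl)-4H-chromen-4-one | COc1cc(-c2cc(=O)c3c(OC(C)C)cc(OC(C)C)c(-c4cc(-c5cc(=O)c6c(OC(C)C)cc(OC(C)C)cc6o5)ccc4OC(C)C)c3o2)ccc1OC(C)C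
A7 | alternative 3 | (Z)-3-{2-[5-(5,7-diisopropoxy-4-oxo-4H-chromen-2-yl)-2-isopropoxyphenyl]-3,5-diisopropoxyphenoxy}-3-(4-isopropoxy-3-methoxyphenyl)prop-2-enoic acid | OC(=O)/C=C(/c1ccc(OC(C)C)c(OC)c1)Oc1cc(OC(C)C)cc(OC(C)C)c1-c1cc(-c2cc(=O)c3c(OC(C)C)cc(OC(C)C)cc3o2)ccc1OC(C)C
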